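**Retrosynthetic overview**

1. Target ⇒ per-benzylated (2R,3S)-flavanone–flavone 11, whose only free phenol is 7''-OH (sulfation, then hydrogenolysis of all benzyl ethers).
2. Flavanone ring C is formed last, by a catalyst-controlled, chalcone-isomerase-like 6-endo oxa-Michael closure of the open α-(flavon-8-yl)-2'-hydroxychalcone 9. This is the synthetic counterpart of the presumed biosynthetic intermediate in which two chalcone-level units are joined Cα–C3' before the heterocycle closes; C2 and C3 are set together.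
3. Chalcone 9 ⇒ deoxybenzoin 7 + 4-(benzyloxy)benzaldehyde 8 (aldol condensation); 7 ⇒ phloroacetophenone ether 2 + 8-iodoflavone 6 (Pd enolate arylation makes the future C3–C8'' bond at the open-chain stage).
4. Flavone ring C'' comes intact from apigenin; its 7-OH alone is masked as a 4-methoxybenzyl (PMB) ether, so it alone is unmasked and sulfated.

Assumption: the target is wanted as drawn (free hydrogen sulfate), so the sodium salt is acidified with one equivalent of HCl at the end; the sodium salt is the form to store.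

**Route**

Step 1
Reactants: 1 2',4',6'-trihydroxyacetophenone
Product: 2 1-[2,4-bis(benzyloxy)-6-hydroxyphenyl]ethan-1-one
Conditions: benzyl bromide (2.05 equiv), K2CO3 (2.2 equiv), DMF, 0 → 23 °C, 16 h
Reagents that add atoms: benzyl bromide, BrCc1ccccc1
Why: Williamson etherification stops at the dibenzyl ether because the last phenol is locked in a hydrogen bond to the acetyl carbonyl and is the least nucleophilic; no stereocentre is formed.

Step 2
Reactants: 3 apigenin
Product: 5 5-(benzyloxy)-2-[4-(benzyloxy)phenyl]-7-[(4-methoxybenzyl)oxy]-4H-chromen-4-one, via 7-O-(4-methoxybenzyl)apigenin 4 (not isolated)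
Conditions: K2CO3 (1.0 equiv), 4-methoxybenzyl chloride (1.05 equiv), DMF, 23 °C, 12 h; then K2CO3 (4 equiv), benzyl bromide (3 equiv), Bu4NI (5 mol%), 70 °C, 12 h; crystallise
Reagents that add atoms: 4-methoxybenzyl chloride, COc1ccc(CCl)cc1; benzyl bromide, BrCc1ccccc1
Why: Two consecutive Williamson etherifications in one pot, in which the most acidic 7-OH takes the single equivalent of PMB chloride first and the 4'-OH and chelated 5-OH are then benzylated under forcing conditions, so that only the oxygen destined for the sulfate carries an oxidatively removable group; no stereocentre is formed.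

Step 3
Reactants: 5 5-(benzyloxy)-2-[4-(benzyloxy)phenyl]-7-[(4-methoxybenzyl)oxy]-4H-chromen-4-one
Product: 6 5-(benzyloxy)-2-[4-(benzyloxy)phenyl]-8-iodo-7-[(4-methoxybenzyl)oxy]-4H-chromen-4-one
Conditions: N-iodosuccinimide (1.1 equiv), CF3CO2H (10 mol%), MeCN/CH2Cl2, 0 → 23 °C, dark
Reagents that add atoms: N-iodosuccinimide, O=C1CCC(=O)N1I
Why: Electrophilic aromatic iodination of a 5,7-dialkoxyflavone goes to C8 (para to 5-OBn, ortho to 7-OPMB) rather than C6 once the 5-oxygen is alkylated, and the catalytic acid is too dilute to cleave the PMB ether.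

Step 4
Reactants: 2 1-[2,4-bis(benzyloxy)-6-hydroxyphenyl]ethan-1-one; 6 5-(benzyloxy)-2-[4-(benzyloxy)phenyl]-8-iodo-7-[(4-methoxybenzyl)oxy]-4H-chromen-4-one
Product: 7 5-(benzyloxy)-2-[4-(benzyloxy)phenyl]-8-{2-[2,4-bis(benzyloxy)-6-hydroxyphenyl]-2-oxoethyl}-7-[(4-methoxybenzyl)oxy]-4H-chromen-4-one
Conditions: Pd(OAc)2 (5 mol%), XPhos (10 mol%), K3PO4 (3.5 equiv), 1,4-dioxane, 100 °C, 16 h
Reagents that add atoms: none
Why: Buchwald–Hartwig–Miura ketone α-arylation (oxidative addition of zerovalent palladium into the C8–I bond, coupling with the potassium enolate of the methyl ketone whose phenol rides along as phenoxide, reductive elimination) stops at mono-arylation because the new CH2 is flanked by two di-ortho-substituted arenes; no stereocentre is formed.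

Step 5
Reactants: 7 the deoxybenzoin from step 4; 8 4-(benzyloxy)benzaldehyde
Product: 9 (E)-1-[2,4-bis(benzyloxy)-6-hydroxyphenyl]-3-[4-(benzyloxy)phenyl]-2-{5-(benzyloxy)-2-[4-(benzyloxy)phenyl]-7-[(4-methoxybenzyl)oxy]-4-oxo-4H-chromen-8-yl}prop-2-en-1-one
Conditions: KOtBu (3.0 equiv), THF/t-BuOH (4:1), 0 → 23 °C, 6 h; pour into ice-cold 0.5 M HCl (to pH 4–5), extract at once, crystallise cold
Reagents that add atoms: none
Why: Claisen–Schmidt aldol condensation with E1cB dehydration, in which excess base holds the product as its 2'-phenoxide (the phenoxide/ring-closed enolate equilibrium lies far on the open side) so that cold acidification releases the un-cyclised chalcone as the thermodynamic E isomer (the two aryl groups cis); no sp3 stereocentre is formed.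

Step 6
Reactants: 9 the open α-(flavon-8-yl)-2'-hydroxychalcone
Product: 10 (2R,3S)-5,7-bis(benzyloxy)-2-[4-(benzyloxy)phenyl]-3-{5-(benzyloxy)-2-[4-(benzyloxy)phenyl]-7-[(4-methoxybenzyl)oxy]-4-oxo-4H-chromen-8-yl}chroman-4-one (2,3-trans)
Conditions: bifunctional squaramide of 9-amino-9-deoxy-epi-quinine or -epi-quinidine carrying a 3,5-bis(trifluoromethyl)phenyl arm (10 mol%, whichever pseudo-enantiomer leads to the 2R flavanone), toluene/CH2Cl2 (4:1), 4 Å molecular sieves, –20 °C, 72 h; cold filtration through SiO2; recrystallise to upgrade ee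
Reagents that add atoms: none
Why: Proposed new method: the closure copies the chalcone-isomerase step on the Cα-arylated chalcone, the quinuclidine nitrogen activating the 2'-OH while the squaramide binds the carbonyl and the developing enolate, and the bulky α-(flavon-8-yl) group confining the enone to one reactive conformer so that the phenol adds to one face of Cβ (6-endo-trig oxa-Michael) to set C2 as R, after which C3 is set by protonation of the enol to give the diequatorial trans (3S) isomer, which is also the thermodynamic one so that any cis isomer epimerises to it; the closest known reaction type is the cinchona thiourea/squaramide-catalysed enantioselective intramolecular oxa-Michael addition of α-substituted 2'-hydroxychalcones (alkylidene β-ketoesters) to flavanones, and the facial sense must be confirmed by ECD on the first run, which settles the choice of catalyst.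

Step 7
Reactants: 10 the (2R,3S)-flavanone 7''-O-PMB ether
Product: 11 (2R,3S)-5,7-bis(benzyloxy)-2-[4-(benzyloxy)phenyl]-3-{5-(benzyloxy)-2-[4-(benzyloxy)phenyl]-7-hydroxy-4-oxo-4H-chromen-8-yl}chroman-4-one
Conditions: DDQ (1.3 equiv), CH2Cl2/pH 7 phosphate buffer (10:1), 0 → 23 °C, 3 h
Reagents that add atoms: none
Why: Oxidative PMB ether cleavage (hydride abstraction to the 4-methoxybenzyl oxocarbenium ion, then hydrolysis) leaves plain benzyl ethers intact, and the neutral buffered medium gives no retro-oxa-Michael opening, so C2 and C3 are untouched.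

Step 8
Reactants: 11 the (2R,3S)-flavanone with free 7''-OH
Product: 13 sodium 5-(benzyloxy)-2-[4-(benzyloxy)phenyl]-8-{(2R,3S)-5,7-bis(benzyloxy)-2-[4-(benzyloxy)phenyl]-4-oxochroman-3-yl}-4-oxo-4H-chromen-7-yl sulfate, via pyridinium sulfate salt 12 (not isolated)
Conditions: SO3·pyridine (5 equiv), pyridine, 40 °C, 8 h; then aq. NaHCO3 to pH 8; C18 chromatography
Reagents that add atoms: sulfur trioxide–pyridine complex, [O-]S(=O)(=O)[n+]1ccccc1; sodium hydrogencarbonate, [Na+].OC([O-])=O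
Why: O-sulfation of the only free phenol with an amine–SO3 complex, pyridine being too weak a base to enolise C3 so that the trans-(2R,3S) centres survive, and bicarbonate work-up giving the stable sodium aryl sulfate free of pyridine (which would poison the next step).

Step 9
Reactants: 13 the per-benzylated sodium sulfate salt
Product: 15 5-hydroxy-2-(4-hydroxyphenyl)-8-[(2R,3S)-5,7-dihydroxy-2-(4-hydroxyphenyl)-4-oxochroman-3-yl]-4-oxo-4H-chromen-7-yl hydrogen sulfate (CNP0271389.1), via debenzylated sodium sulfate salt 14 (not isolated)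
Conditions: H2 (1 atm), Pd/C (10 wt%), THF/MeOH/H2O (4:4:1), 23 °C, 8 h; filter; then HCl (1.0 equiv, 0.1 M aq.), 0 °C, freeze-dry at once
Reagents that add atoms: none
Why: Catalytic hydrogenolysis removes the five benzyl ethers under neutral conditions that the aryl sulfate monoester, the flavone C2''=C3'' bond and the flavanone stereocentres survive, and one equivalent of acid then gives the hydrogen sulfate as drawn.

**Compound list**

1 | 2',4',6'-trihydroxyacetophenone | CC(=O)c1c(O)cc(O)cc1O | starting material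
2 | 1-[2,4-bis(benzyloxy)-6-hydroxyphenyl]ethan-1-one | CC(=O)c1c(O)cc(OCc2ccccc2)cc1OCc1ccccc1 | intermediate
3 | apigenin | O=c1cc(-c2ccc(O)cc2)oc2cc(O)cc(O)c12 | starting material
4 | 7-O-(4-methoxybenzyl)apigenin | O=c1cc(-c2ccc(O)cc2)oc2cc(OCc3ccc(OC)cc3)cc(O)c12 | intermediate (not isolated)
5 | 5-(benzyloxy)-2-[4-(benzyloxy)phenyl]-7-[(4-methoxybenzyl)oxy]-4H-chromen-4-one | O=c1cc(-c2ccc(OCc3ccccc3)cc2)oc2cc(OCc3ccc(OC)cc3)cc(OCc3ccccc3)c12 | intermediate
6 | 5-(benzyloxy)-2-[4-(benzyloxy)phenyl]-8-iodo-7-[(4-methoxybenzyl)oxy]-4H-chromen-4-one | O=c1cc(-c2ccc(OCc3ccccc3)cc2)oc2c(I)c(OCc3ccc(OC)cc3)cc(OCc3ccccc3)c12 | intermediate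
7 | 5-(benzyloxy)-2-[4-(benzyloxy)phenyl]-8-{2-[2,4-bis(benzyloxy)-6-hydroxyphenyl]-2-oxoethyl}-7-[(4-methoxybenzyl)oxy]-4H-chromen-4-one | O=C(Cc1c(OCc2ccc(OC)cc2)cc(OCc2ccccc2)c2c(=O)cc(-c3ccc(OCc4ccccc4)cc3)oc12)c1c(O)cc(OCc2ccccc2)cc1OCc1ccccc1 | intermediate
8 | 4-(benzyloxy)benzaldehyde | O=Cc1ccc(OCc2ccccc2)cc1 | starting material
9 | (E)-1-[2,4-bis(benzyloxy)-6-hydroxyphenyl]-3-[4-(benzyloxy)phenyl]-2-{5-(benzyloxy)-2-[4-(benzyloxy)phenyl]-7-[(4-methoxybenzyl)oxy]-4-oxo-4H-chromen-8-yl}prop-2-en-1-one | O=C(/C(=C/c1ccc(OCc2ccccc2)cc1)c1c(OCc2ccc(OC)cc2)cc(OCc2ccccc2)c2c(=O)cc(-c3ccc(OCc4ccccc4)cc3)oc12)c1c(O)cc(OCc2ccccc2)cc1OCc1ccccc1 | intermediate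
10 | (2R,3S)-5,7-bis(benzyloxy)-2-[4-(benzyloxy)phenyl]-3-{5-(benzyloxy)-2-[4-(benzyloxy)phenyl]-7-[(4-methoxybenzyl)oxy]-4-oxo-4H-chromen-8-yl}chroman-4-one | O=C1c2c(OCc3ccccc3)cc(OCc3ccccc3)cc2O[C@@H](c2ccc(OCc3ccccc3)cc2)[C@@H]1c1c(OCc2ccc(OC)cc2)cc(OCc2ccccc2)c2c(=O)cc(-c3ccc(OCc4ccccc4)cc3)oc12 | intermediate
11 | (2R,3S)-5,7-bis(benzyloxy)-2-[4-(benzyloxy)phenyl]-3-{5-(benzyloxy)-2-[4-(benzyloxy)phenyl]-7-hydroxy-4-oxo-4H-chromen-8-yl}chroman-4-one | O=C1c2c(OCc3ccccc3)cc(OCc3ccccc3)cc2O[C@@H](c2ccc(OCc3ccccc3)cc2)[C@@H]1c1c(O)cc(OCc2ccccc2)c2c(=O)cc(-c3ccc(OCc4ccccc4)cc3)oc12 | intermediate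
12 | pyridinium 5-(benzyloxy)-2-[4-(benzyloxy)phenyl]-8-{(2R,3S)-5,7-bis(benzyloxy)-2-[4-(benzyloxy)phenyl]-4-oxochroman-3-yl}-4-oxo-4H-chromen-7-yl sulfate | O=C1c2c(OCc3ccccc3)cc(OCc3ccccc3)cc2O[C@@H](c2ccc(OCc3ccccc3)cc2)[C@@H]1c1c(OS(=O)(=O)[O-])cc(OCc2ccccc2)c2c(=O)cc(-c3ccc(OCc4ccccc4)cc3)oc12.c1cc[nH+]cc1 | intermediate (not isolated)
13 | sodium 5-(benzyloxy)-2-[4-(benzyloxy)phenyl]-8-{(2R,3S)-5,7-bis(benzyloxy)-2-[4-(benzyloxy)phenyl]-4-oxochroman-3-yl}-4-oxo-4H-chromen-7-yl sulfate | O=C1c2c(OCc3ccccc3)cc(OCc3ccccc3)cc2O[C@@H](c2ccc(OCc3ccccc3)cc2)[C@@H]1c1c(OS(=O)(=O)[O-])cc(OCc2ccccc2)c2c(=O)cc(-c3ccc(OCc4ccccc4)cc3)oc12.[Na+] | intermediate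
14 | sodium 5-hydroxy-2-(4-hydroxyphenyl)-8-[(2R,3S)-5,7-dihydroxy-2-(4-hydroxyphenyl)-4-oxochroman-3-yl]-4-oxo-4H-chromen-7-yl sulfate | O=C1c2c(O)cc(O)cc2O[C@@H](c2ccc(O)cc2)[C@@H]1c1c(OS(=O)(=O)[O-])cc(O)c2c(=O)cc(-c3ccc(O)cc3)oc12.[Na+] | intermediate (not isolated)
15 | 5-hydroxy-2-(4-hydroxyphenyl)-8-[(2R,3S)-5,7-dihydroxy-2-(4-hydroxyphenyl)-4-oxochroman-3-yl]-4-oxo-4H-chromen-7-yl hydrogen sulfate (CNP0271389.1) | O=C1c2c(O)cc(O)cc2O[C@@H](c2ccc(O)cc2)[C@@H]1c1c(OS(=O)(=O)O)cc(O)c2c(=O)cc(-c3ccc(O)cc3)oc12 | target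

**Step count and risk**

Total steps: 9. Longest linear sequence: 8 (apigenin 3 → 15, steps 2–9).

Three steps most likely to fail, most likely first:

Step 6 (level and sense of enantioselectivity are untested on an α-aryl chalcone this hindered, and an E/Z mixture of 9 would erode ee). Fallback, setting out from 9 and coming back at 10: 9 is closed without chiral control (NaOAc, EtOH, reflux) to the racemic trans-flavanone, that is 10 together with its mirror image, (2S,3R)-5,7-bis(benzyloxy)-2-[4-(benzyloxy)phenyl]-3-{5-(benzyloxy)-2-[4-(benzyloxy)phenyl]-7-[(4-methoxybenzyl)oxy]-4-oxo-4H-chromen-8-yl}chroman-4-one F3. The two are separated by preparative supercritical-fluid chromatography on an amylose carbamate phase to give 10. F3 is not wasted: KOtBu in THF at 0 °C followed by cold HCl reopens it to 9, which is closed again.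

Step 5 (the methylene of 7 sits between two di-ortho-substituted aryl groups, so the condensation may stall, and 9 may close prematurely on work-up). Fallback, setting out from 7 and coming back at 10: 7 is closed with N,N-dimethylformamide dimethyl acetal (toluene, 90 °C) to the isoflavone-type chromone 5,7-bis(benzyloxy)-3-{5-(benzyloxy)-2-[4-(benzyloxy)phenyl]-7-[(4-methoxybenzyl)oxy]-4-oxo-4H-chromen-8-yl}-4H-chromen-4-one F2. The C2 aryl group is then added by enantioselective conjugate addition of 4-(benzyloxy)phenylboronic acid (Pd(OCOCF3)2, 5 mol%; 4-tert-butyl-2-(pyridin-2-yl)-4,5-dihydrooxazole as the enantiomer that gives 2R; NH4PF6; water; 1,2-dichloroethane, 60 °C). Protonation of the resulting enolate gives the 2,3-trans isomer 10, so steps 5 and 6 are bypassed.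

Step 4 (the chelated phenoxide–enolate of 2 may bind palladium through oxygen and resist C–C reductive elimination; the iodide is di-ortho-substituted). Fallback, setting out from 2 (with 6) and coming back at 7: 2 is doubly silylated (LiN(SiMe3)2, 2.2 equiv; Me3SiCl, 2.4 equiv; THF, –78 °C) to the neutral silyl enol ether trimethyl({1-[2,4-bis(benzyloxy)-6-[(trimethylsilyl)oxy]phenyl]ethenyl}oxy)silane F1. F1 is coupled with 6 through its tin enolate under base-free conditions (Bu3SnF, 1.1 equiv; PdCl2[P(o-tol)3]2, 5 mol%; toluene, 100 °C). Aqueous KF work-up removes both silyl groups and gives 7.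

**Further compounds**

F1 | step 4 | trimethyl({1-[2,4-bis(benzyloxy)-6-[(trimethylsilyl)oxy]phenyl]ethenyl}oxy)silane | C=C(O[Si](C)(C)C)c1c(O[Si](C)(C)C)cc(OCc2ccccc2)cc1OCc1ccccc1
F2 | step 5 | 5,7-bis(benzyloxy)-3-{5-(benzyloxy)-2-[4-(benzyloxy)phenyl]-7-[(4-methoxybenzyl)oxy]-4-oxo-4H-chromen-8-yl}-4H-chromen-4-one | O=c1c(-c2c(OCc3ccc(OC)cc3)cc(OCc3ccccc3)c3c(=O)cc(-c4ccc(OCc5ccccc5)cc4)oc23)coc2cc(OCc3ccccc3)cc(OCc3ccccc3)c12
F3 | step 6 | (2S,3R)-5,7-bis(benzyloxy)-2-[4-(benzyloxy)phenyl]-3-{5-(benzyloxy)-2-[4-(benzyloxy)phenyl]-7-[(4-methoxybenzyl)oxy]-4-oxo-4H-chromen-8-yl}chroman-4-one | O=C1c2c(OCc3ccccc3)cc(OCc3ccccc3)cc2O[C@H](c2ccc(OCc3ccccc3)cc2)[C@H]1c1c(OCc2ccc(OC)cc2)cc(OCc2ccccc2)c2c(=O)cc(-c3ccc(OCc4ccccc4)cc3)oc12
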